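Imd4, the tris adduct, is a middle rung (a consecutive intermediate): Rgt is proposed to make it from Imd3 and to carry it on to Imd5.

| flask | Sbt | Rgt | remark | time |
|---|---|---|---|---|
| autumn | 10 mM | 0.81 equiv | run made earlier |  |
| winter | 10 mM | 1.5 equiv | run made earlier |  |
| midnight | 10 mM | 3.6 equiv | run made earlier |  |
| south | 10 mM | 0.800 equiv |  | 40 h |
| north-west | 10 mM | 2.00 equiv |  | 40 h |
| south-east | 10 mM | 3.00 equiv |  | 40 h |

- autumn (time / h: Imd4 / %): 8.00: 0; 15.0: 0.5; 25.0: 1.1; 30.0: 1.2; 40.0: 1.1
- winter (time / h: Imd4 / %): 8.00: 1.2; 15.0: 3.7; 25.0: 5.5; 30.0: 6.7; 40.0: 8.1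
- midnight (time / h: Imd4 / %): 3.00: 4.3; 6.00: 8.4; 12.0: 13.1; 20.0: 15.8; 40.0: 14.7

(scatter of a reading: 0.3 percentage points)

* final Imd4, as a percentage of the Sbt charged, for each flask in turn (south, north-west, south-east)

- in percentages every species weighs as the Sbt in it: one Ofp counts as two
- steps that have been proposed: Rgt + Imd3 -> Imd4; Rgt + Imd4 -> Imd5; Sbt + Imd2 -> Ofp; Sbt + Rgt -> Imd2; Rgt <-> Imd; Rgt + Imd2 -> Imd3

Two amounts read from the runs carry this reckoning of the last reading of Imd4. The first is a gain. From autumn to winter that reading climbs from 1.1% to 8.1%, which is 10 percentage points per equivalent of Rgt, and the winter readings still rise up to 40.0 h. The second is a ceiling, itself a reading with a scatter of 0.3 points. Midnight reads 15.8% at 20.0 h and then a lower 14.7% at 40.0 h, so in midnight loss has overtaken making.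

The gain line meets the ceiling at the crossing charge, 2.26 equiv. South and north-west stand below it, so the line gives 0.999% for south and 13.2% for north-west. South-east stands above it, so this reckoning takes the ceiling, 15.8%, and not the line's 23.3%.

The forecast gives 1.1%, 12% and 15%, and says of south-east that “it should be just past that peak”.

South, north-west and south-east give 1.19%, 12.7% and 15.7% of Imd4.

    Rgt + Imd3 → Imd4 (k = 52.0 /M/h)
    Rgt + Imd4 → Imd5 (k = 7.60 /M/h)
    Sbt + Imd2 → Ofp (k = 7.80 /M/h)
    Sbt + Rgt → Imd2 (k = 49.0 /M/h)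
    Rgt ⇌ Imd (K = 1.10, k = 0.390 /h)
    Rgt + Imd2 → Imd3 (k = 2.20 /M/h)

Held against the crossing of 2.26 equiv, north-west lies below it and ends 0.50 points under the gain line, while south-east lies above it and ends 0.1 points under the ceiling. At 40.0 h, north-west holds less Imd5 than Imd4, 8.02% against 12.7%, whereas south-east holds more, 23.1% against 15.7%.

The readings were computed with made-up constants.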